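Rings are lettered A to H from the 2,4,6-trihydroxyphenoxy end, and each ring is numbered from C1, the carbon bonded to the ether oxygen coming from the preceding ring. The plan rests on the C4–OH groups of rings C, E, F, G and H, each para to C1: every one is traced back to a C4–CHO group that first activates C1–F for ether formation and is then turned into oxygen.
Target ⇐ sixteenfold O-demethylation ⇐ octamer pentaphenol ⇐ fivefold Baeyer-Villiger oxidation ⇐ octamer pentaaldehyde.
Octamer pentaaldehyde ⇐ seven SNAr diaryl ether couplings in the order A–B, B–C, C–D, D–E, E–F, F–G, G–H, each phenoxide displacing a fluoride para to the activating group; the ortho phenols of rings C, E, F and G travel as allyl ethers.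
Repair: the ring D formyl group has to be oxidised to the ring D phenol while ring C already carries its para activator, so ring C enters as a nitrile (inert to peracid) and is reduced to the aldehyde right after that oxidation.
No ring is formed anywhere; all eight benzene rings come from the building blocks.

Key step: step 26

Remark: 3-fluoro-2-methoxyphenol is taken as a catalogue compound, and allyl ethers are chosen as phenol protection because they come off without hydrogen or acid in the presence of several aryl aldehydes.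

Step 1
Reactants: 1 4-fluoro-2,6-dimethoxybenzaldehyde
Product: 2 3-bromo-4-fluoro-2,6-dimethoxybenzaldehyde
Conditions: NBS (1.0 equiv), MeCN, 0 °C to rt
Reagents that add atoms: N-bromosuccinimide, O=C1CCC(=O)N1Br
Why: Electrophilic aromatic bromination should occur at C3 (equivalent to C5), the only open ring position, which is ortho to one methoxy group and para to the other, and the first bromine deactivates the ring against a second substitution.

Step 2
Reactants: 2 3-bromo-4-fluoro-2,6-dimethoxybenzaldehyde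
Product: 4 4-fluoro-3-hydroxy-2,6-dimethoxybenzaldehyde, via aryl pinacol boronate 3 (not isolated)
Conditions: B2pin2, Pd(dppf)Cl2 (cat.), KOAc, dioxane, 90 °C; then NaBO3·4H2O, THF/H2O, rt
Reagents that add atoms: sodium perborate, [Na+].[O-]OB=O
Why: Miyaura borylation of the aryl bromide and oxidation of the C–B bond by perborate (1,2-aryl shift from boron to oxygen) should give the phenol under conditions mild enough to spare the hindered aldehyde and the C–F bond.

Step 3
Reactants: 4 4-fluoro-3-hydroxy-2,6-dimethoxybenzaldehyde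
Product: 5 3-(allyloxy)-4-fluoro-2,6-dimethoxybenzaldehyde (ring G block)
Conditions: allyl bromide, K2CO3, DMF, rt
Reagents that add atoms: allyl bromide, C=CCBr
Why: Williamson ether synthesis; O-allylation of the phenoxide at room temperature is far faster than any SNAr at the neighbouring C–F bond, which the phenoxide itself deactivates.

Step 4
Reactants: 5 3-(allyloxy)-4-fluoro-2,6-dimethoxybenzaldehyde
Product: 7 3-(allyloxy)-4-fluoro-2,6-dimethoxybenzonitrile (ring C block), via aldoxime 6 (not isolated)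
Conditions: NH2OH·HCl, NaOAc, EtOH, 60 °C; then Ac2O, 120 °C
Reagents that add atoms: hydroxylamine hydrochloride, Cl.NO
Why: Condensation to the aldoxime and dehydration of its O-acetate is the standard aldehyde-to-nitrile conversion, and the nitrile keeps C4–F activated for SNAr while being inert to the peracid used later on ring D.

Step 5
Reactants: 1 4-fluoro-2,6-dimethoxybenzaldehyde
Product: 8 4-fluoro-2-hydroxy-6-methoxybenzaldehyde
Conditions: BCl3 (1.1 equiv), CH2Cl2, −78 to 0 °C; then H2O
Reagents that add atoms: none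
Why: Chelation-controlled ether cleavage: BCl3 bound to the formyl oxygen cleaves one ortho O–CH3 bond, and the six-membered boron chelate thus formed should protect the second methoxy group at this temperature.

Step 6
Reactants: 8 4-fluoro-2-hydroxy-6-methoxybenzaldehyde
Product: 9 2-(allyloxy)-4-fluoro-6-methoxybenzaldehyde (ring F block)
Conditions: allyl bromide, K2CO3, DMF, rt
Reagents that add atoms: allyl bromide, C=CCBr
Why: Williamson ether synthesis on the salicylaldehyde-type phenoxide, needed because a free ortho phenoxide would switch off the para C–F bond towards SNAr.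

Step 7
Reactants: 10 3-fluoro-2-methoxyphenol
Product: 11 4-fluoro-2-hydroxy-3-methoxybenzaldehyde
Conditions: (CH2O)n, MgCl2, Et3N, MeCN, reflux
Reagents that add atoms: paraformaldehyde (formaldehyde), C=O
Why: Magnesium-mediated ortho-formylation (Casnati-Skattebøl reaction) delivers formaldehyde inside the magnesium phenoxide to the only free ortho carbon, which lies para to fluorine, and a second formaldehyde takes up hydride to give the aldehyde.

Step 8
Reactants: 11 4-fluoro-2-hydroxy-3-methoxybenzaldehyde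
Product: 12 5-bromo-4-fluoro-2-hydroxy-3-methoxybenzaldehyde
Conditions: Br2, NaOAc, AcOH, rt
Reagents that add atoms: bromine, BrBr
Why: Electrophilic aromatic bromination should go to C5, para to the free hydroxyl and meta to the formyl group, as it does in ortho-vanillin, since C6 is activated only by the 3-methoxy group.

Step 9
Reactants: 12 5-bromo-4-fluoro-2-hydroxy-3-methoxybenzaldehyde
Product: 13 5-bromo-4-fluoro-2,3-dimethoxybenzaldehyde
Conditions: MeI, K2CO3, DMF, 40 °C
Reagents that add atoms: iodomethane, CI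
Why: Williamson methylation of the hydrogen-bonded phenol fixes the second methoxy group of ring E once the phenol has directed the bromine.

Step 10
Reactants: 13 5-bromo-4-fluoro-2,3-dimethoxybenzaldehyde
Product: 15 4-fluoro-5-hydroxy-2,3-dimethoxybenzaldehyde, via aryl pinacol boronate 14 (not isolated)
Conditions: B2pin2, Pd(dppf)Cl2 (cat.), KOAc, dioxane, 90 °C; then NaBO3·4H2O, THF/H2O, rt
Reagents that add atoms: sodium perborate, [Na+].[O-]OB=O
Why: Miyaura borylation followed by perborate oxidation of the C–B bond, as in step 2, here on a bromide with only one bulky neighbour.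

Step 11
Reactants: 15 4-fluoro-5-hydroxy-2,3-dimethoxybenzaldehyde
Product: 16 5-(allyloxy)-4-fluoro-2,3-dimethoxybenzaldehyde (ring E block)
Conditions: allyl bromide, K2CO3, DMF, rt
Reagents that add atoms: allyl bromide, C=CCBr
Why: Williamson ether synthesis, which masks the phenol so that C4–F stays activated by the para formyl group.

Step 12
Reactants: 17 2,4,6-trimethoxyphenol; 1 4-fluoro-2,6-dimethoxybenzaldehyde
Product: 18 A-B dimer aldehyde (2,6-dimethoxy-4-(2,4,6-trimethoxyphenoxy)benzaldehyde)
Conditions: K2CO3, DMF, 110 °C, Ar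
Reagents that add atoms: none
Why: SNAr: the phenoxide adds to C4 of 1, the Meisenheimer adduct is stabilised by the para formyl group, and fluoride leaves.

Step 13
Reactants: 18 A-B dimer aldehyde
Product: 20 A-B dimer phenol (2,6-dimethoxy-4-(2,4,6-trimethoxyphenoxy)phenol), via dimer aryl formate 19 (not isolated)
Conditions: mCPBA, NaHCO3, CH2Cl2, 0 °C to rt; then K2CO3, MeOH, rt, Ar
Reagents that add atoms: mCPBA, O=C(OO)c1cccc(Cl)c1
Why: Baeyer-Villiger (Dakin-type) oxidation: the aryl group with two ortho methoxy groups and a para aryloxy group migrates in the Criegee adduct, and methanolysis of the formate gives the phenol.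

Step 14
Reactants: 20 A-B dimer phenol; 7 3-(allyloxy)-4-fluoro-2,6-dimethoxybenzonitrile
Product: 21 A-B-C trimer nitrile allyl ether (ring C 4-cyano and 6-allyloxy)
Conditions: Cs2CO3, DMF, 100 °C, Ar
Reagents that add atoms: none
Why: SNAr with the nitrile as para activator; fluoride is the only good leaving group and the adjacent allyloxy group is small enough to let the hindered phenoxide add.

Step 15
Reactants: 21 A-B-C trimer nitrile allyl ether
Product: 22 A-B-C trimer nitrile phenol (ring C 4-cyano and 6-hydroxy)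
Conditions: Pd(PPh3)4 (cat.), K2CO3, MeOH/THF, rt
Reagents that add atoms: none
Why: Zerovalent palladium ionises the allyl–O bond (Tsuji-Trost type) and methanol/carbonate traps the π-allyl complex as allyl methyl ether, which frees the phenol without touching the nitrile.

Step 16
Reactants: 22 A-B-C trimer nitrile phenol; 1 4-fluoro-2,6-dimethoxybenzaldehyde
Product: 23 A-B-C-D tetramer (ring C 4-cyano; ring D 4-formyl)
Conditions: Cs2CO3, DMF, 110 °C, Ar
Reagents that add atoms: none
Why: SNAr at the unhindered C4–F of 1, activated by the para formyl group.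

Step 17
Reactants: 23 A-B-C-D tetramer (ring C 4-cyano; ring D 4-formyl)
Product: 25 A-B-C-D tetramer phenol (ring C 4-cyano; ring D 4-hydroxy), via tetramer aryl formate 24 (not isolated)
Conditions: mCPBA, NaHCO3, CH2Cl2, 0 °C to rt; then K2CO3, MeOH, rt, Ar
Reagents that add atoms: mCPBA, O=C(OO)c1cccc(Cl)c1
Why: Baeyer-Villiger oxidation of the only formyl group present, while the nitrile on ring C does not react with peracid, so ring C keeps its para carbon substituent.

Step 18
Reactants: 25 A-B-C-D tetramer phenol (ring C 4-cyano; ring D 4-hydroxy)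
Product: 27 A-B-C-D tetramer phenol aldehyde (ring C 4-formyl; ring D 4-hydroxy), via ring C aldimine 26 (not isolated)
Conditions: i-Bu2AlH (DIBAL-H, 3 equiv), CH2Cl2, −78 to 0 °C; then 1 M HCl, THF, rt
Reagents that add atoms: water, O
Why: DIBAL-H adds once to the nitrile to give an N-aluminio aldimine that acid hydrolyses to the aldehyde; no other reducible group is present at this stage and the extra hydride covers the free phenol.

Step 19
Reactants: 27 A-B-C-D tetramer phenol aldehyde; 16 5-(allyloxy)-4-fluoro-2,3-dimethoxybenzaldehyde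
Product: 28 A-to-E pentamer allyl ether (formyl on C4 of rings C/E; allyloxy on C2 of ring E)
Conditions: Cs2CO3, DMSO, 120 °C, Ar
Reagents that add atoms: none
Why: SNAr; the para formyl group of 16 has only one ortho substituent and stays coplanar, so it activates C4–F well, and fluoride is small enough for the addition although four ortho oxygens flank the new ether.

Step 20
Reactants: 28 A-to-E pentamer allyl ether
Product: 29 A-to-E pentamer phenol (ring E 2-hydroxy)
Conditions: Pd(PPh3)4 (cat.), K2CO3, MeOH/THF, rt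
Reagents that add atoms: none
Why: Zerovalent palladium-catalysed deallylation as in step 15, which should leave the two aryl aldehydes untouched.

Step 21
Reactants: 29 A-to-E pentamer phenol; 9 2-(allyloxy)-4-fluoro-6-methoxybenzaldehyde
Product: 30 A-to-F hexamer allyl ether (formyl on C4 of rings C/E/F; allyloxy on C5 of ring F)
Conditions: Cs2CO3, DMF, 90 °C, Ar
Reagents that add atoms: none
Why: SNAr at a fluoride flanked by two hydrogens and activated by the para formyl group, the least hindered coupling of the series.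

Step 22
Reactants: 30 A-to-F hexamer allyl ether
Product: 31 A-to-F hexamer phenol (ring F 5-hydroxy)
Conditions: Pd(PPh3)4 (cat.), K2CO3, MeOH/THF, rt
Reagents that add atoms: none
Why: Zerovalent palladium-catalysed deallylation as in step 15, which frees the phenol ortho to the ring F formyl group.

Step 23
Reactants: 31 A-to-F hexamer phenol; 5 3-(allyloxy)-4-fluoro-2,6-dimethoxybenzaldehyde
Product: 32 A-to-G heptamer allyl ether (formyl on C4 of rings C/E/F/G; allyloxy on C6 of ring G)
Conditions: Cs2CO3, DMSO, 110 °C, Ar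
Reagents that add atoms: none
Why: SNAr; the phenoxide ortho to a formyl group is a weaker nucleophile, so Cs2CO3 in DMSO is used, and C4–F of 5 is the only position that carries a good leaving group para to a formyl group.

Step 24
Reactants: 32 A-to-G heptamer allyl ether
Product: 33 A-to-G heptamer phenol (ring G 6-hydroxy)
Conditions: Pd(PPh3)4 (cat.), K2CO3, MeOH/THF, rt
Reagents that add atoms: none
Why: Zerovalent palladium-catalysed deallylation as in step 15, compatible with the four aryl aldehydes.

Step 25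
Reactants: 33 A-to-G heptamer phenol; 1 4-fluoro-2,6-dimethoxybenzaldehyde
Product: 34 octamer pentaaldehyde (formyl on C4 of rings C/E/F/G/H; all other oxygens methylated)
Conditions: Cs2CO3, DMF, 110 °C, Ar
Reagents that add atoms: none
Why: SNAr of the ring G phenoxide at the unhindered C4–F of 1, activated by the para formyl group, completes the chain.

Step 26
Reactants: 34 octamer pentaaldehyde
Product: 36 octamer pentaphenol (hydroxyl on C4 of rings C/E/F/G/H; sixteen methoxy groups), via octamer pentaformate 35 (not isolated)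
Conditions: mCPBA (excess), Na2HPO4, CH2Cl2, 0 °C to rt; then K2CO3, MeOH, 0 °C, Ar
Reagents that add atoms: mCPBA, O=C(OO)c1cccc(Cl)c1
Why: Each formyl carbonyl adds the peracid to give a Criegee adduct, from which the aryl group migrates to oxygen with loss of 3-chlorobenzoate to give an aryl formate; carbonate-catalysed methanolysis then frees the phenol, so five C(aryl)–CHO bonds on C4 of rings C, E, F, G and H become five C(aryl)–O bonds in one operation. The closest known reaction type is the Baeyer-Villiger (Dakin-type) oxidation of alkoxy- and aryloxybenzaldehydes to phenols, already used in this route on rings B and D (steps 13 and 17). No ring is closed and no stereocentre is formed. The step needs aryl migration to win over hydride migration, which would give benzoic acids, and this is secured because every formyl-bearing ring has the ether oxygen on C1 para to the formyl group and at least one ortho methoxy or aryloxy donor. It also needs the peracid to spare the electron-rich rings A, B and D, which the solid phosphate buffer, the low temperature and a limited excess of oxidant should ensure.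

Step 27
Reactants: 36 octamer pentaphenol
Product: 37 CNP0309601.0 (target)
Conditions: BBr3 (excess), CH2Cl2, −78 °C to rt; then MeOH, H2O, Ar
Reagents that add atoms: none
Why: Lewis acid-mediated ether cleavage: BBr3 coordinates each methoxy oxygen and bromide attacks the methyl carbon by SN2, whereas the diaryl ether oxygens have no carbon open to SN2 and stay intact.

Compound list
1 | 4-fluoro-2,6-dimethoxybenzaldehyde | COc1cc(F)cc(OC)c1C=O | starting material
2 | 3-bromo-4-fluoro-2,6-dimethoxybenzaldehyde | COc1cc(F)c(Br)c(OC)c1C=O | intermediate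
3 | 4-fluoro-2,6-dimethoxy-3-(4,4,5,5-tetramethyl-1,3,2-dioxaborolan-2-yl)benzaldehyde | COc1cc(F)c(B2OC(C)(C)C(C)(C)O2)c(OC)c1C=O | intermediate
4 | 4-fluoro-3-hydroxy-2,6-dimethoxybenzaldehyde | COc1cc(F)c(O)c(OC)c1C=O | intermediate
5 | 3-(allyloxy)-4-fluoro-2,6-dimethoxybenzaldehyde (ring G block) | C=CCOc1c(F)cc(OC)c(C=O)c1OC | intermediate
6 | (E)-3-(allyloxy)-4-fluoro-2,6-dimethoxybenzaldehyde oxime | C=CCOc1c(F)cc(OC)c(/C=N/O)c1OC | intermediate
7 | 3-(allyloxy)-4-fluoro-2,6-dimethoxybenzonitrile (ring C block) | C=CCOc1c(F)cc(OC)c(C#N)c1OC | intermediate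
8 | 4-fluoro-2-hydroxy-6-methoxybenzaldehyde | COc1cc(F)cc(O)c1C=O | intermediate
9 | 2-(allyloxy)-4-fluoro-6-methoxybenzaldehyde (ring F block) | C=CCOc1cc(F)cc(OC)c1C=O | intermediate
10 | 3-fluoro-2-methoxyphenol | COc1c(O)cccc1F | starting material
11 | 4-fluoro-2-hydroxy-3-methoxybenzaldehyde | COc1c(F)ccc(C=O)c1O | intermediate
12 | 5-bromo-4-fluoro-2-hydroxy-3-methoxybenzaldehyde | COc1c(F)c(Br)cc(C=O)c1O | intermediate
13 | 5-bromo-4-fluoro-2,3-dimethoxybenzaldehyde | COc1c(F)c(Br)cc(C=O)c1OC | intermediate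
14 | 4-fluoro-2,3-dimethoxy-5-(4,4,5,5-tetramethyl-1,3,2-dioxaborolan-2-yl)benzaldehyde | COc1c(F)c(B2OC(C)(C)C(C)(C)O2)cc(C=O)c1OC | intermediate
15 | 4-fluoro-5-hydroxy-2,3-dimethoxybenzaldehyde | COc1c(F)c(O)cc(C=O)c1OC | intermediate
16 | 5-(allyloxy)-4-fluoro-2,3-dimethoxybenzaldehyde (ring E block) | C=CCOc1cc(C=O)c(OC)c(OC)c1F | intermediate
17 | 2,4,6-trimethoxyphenol | COc1cc(OC)c(O)c(OC)c1 | starting material
18 | A-B dimer aldehyde, 2,6-dimethoxy-4-(2,4,6-trimethoxyphenoxy)benzaldehyde | COc1cc(OC)c(Oc2cc(OC)c(C=O)c(OC)c2)c(OC)c1 | intermediate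
19 | A-B dimer aryl formate, 2,6-dimethoxy-4-(2,4,6-trimethoxyphenoxy)phenyl formate | COc1cc(OC)c(Oc2cc(OC)c(OC=O)c(OC)c2)c(OC)c1 | intermediate
20 | A-B dimer phenol, 2,6-dimethoxy-4-(2,4,6-trimethoxyphenoxy)phenol | COc1cc(OC)c(Oc2cc(OC)c(O)c(OC)c2)c(OC)c1 | intermediate
21 | A-B-C trimer nitrile allyl ether (ring C: 4-cyano, 3,5-dimethoxy, 6-allyloxy) | COc1cc(OC)c(Oc2cc(OC)c(Oc3cc(OC)c(C#N)c(OC)c3OCC=C)c(OC)c2)c(OC)c1 | intermediate
22 | A-B-C trimer nitrile phenol (ring C: 4-cyano, 6-hydroxy) | COc1cc(OC)c(Oc2cc(OC)c(Oc3cc(OC)c(C#N)c(OC)c3O)c(OC)c2)c(OC)c1 | intermediate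
23 | A-B-C-D tetramer (ring C 4-cyano; ring D 4-formyl) | COc1cc(OC)c(Oc2cc(OC)c(Oc3cc(OC)c(C#N)c(OC)c3Oc3cc(OC)c(C=O)c(OC)c3)c(OC)c2)c(OC)c1 | intermediate
24 | A-B-C-D tetramer aryl formate (ring C 4-cyano; ring D 4-formyloxy) | COc1cc(OC)c(Oc2cc(OC)c(Oc3cc(OC)c(C#N)c(OC)c3Oc3cc(OC)c(OC=O)c(OC)c3)c(OC)c2)c(OC)c1 | intermediate
25 | A-B-C-D tetramer phenol (ring C 4-cyano; ring D 4-hydroxy) | COc1cc(OC)c(Oc2cc(OC)c(Oc3cc(OC)c(C#N)c(OC)c3Oc3cc(OC)c(O)c(OC)c3)c(OC)c2)c(OC)c1 | intermediate
26 | A-B-C-D tetramer aldimine (ring C 4-CH=NH; ring D 4-hydroxy), shown N-protonated after quench | COc1cc(OC)c(Oc2cc(OC)c(Oc3cc(OC)c(C=N)c(OC)c3Oc3cc(OC)c(O)c(OC)c3)c(OC)c2)c(OC)c1 | intermediate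
27 | A-B-C-D tetramer phenol aldehyde (ring C 4-formyl; ring D 4-hydroxy) | COc1cc(OC)c(Oc2cc(OC)c(Oc3cc(OC)c(C=O)c(OC)c3Oc3cc(OC)c(O)c(OC)c3)c(OC)c2)c(OC)c1 | intermediate
28 | A-to-E pentamer allyl ether (formyl on C4 of rings C and E; ring E 2-allyloxy, 5,6-dimethoxy) | COc1cc(OC)c(Oc2cc(OC)c(Oc3cc(OC)c(C=O)c(OC)c3Oc3cc(OC)c(Oc4c(OCC=C)cc(C=O)c(OC)c4OC)c(OC)c3)c(OC)c2)c(OC)c1 | intermediate
29 | A-to-E pentamer phenol (ring E 2-hydroxy) | COc1cc(OC)c(Oc2cc(OC)c(Oc3cc(OC)c(C=O)c(OC)c3Oc3cc(OC)c(Oc4c(O)cc(C=O)c(OC)c4OC)c(OC)c3)c(OC)c2)c(OC)c1 | intermediate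
30 | A-to-F hexamer allyl ether (formyl on C4 of rings C, E and F; ring F 3-methoxy, 5-allyloxy) | COc1cc(OC)c(Oc2cc(OC)c(Oc3cc(OC)c(C=O)c(OC)c3Oc3cc(OC)c(Oc4c(Oc5cc(OC)c(C=O)c(OCC=C)c5)cc(C=O)c(OC)c4OC)c(OC)c3)c(OC)c2)c(OC)c1 | intermediate
31 | A-to-F hexamer phenol (ring F 5-hydroxy) | COc1cc(OC)c(Oc2cc(OC)c(Oc3cc(OC)c(C=O)c(OC)c3Oc3cc(OC)c(Oc4c(Oc5cc(OC)c(C=O)c(O)c5)cc(C=O)c(OC)c4OC)c(OC)c3)c(OC)c2)c(OC)c1 | intermediate
32 | A-to-G heptamer allyl ether (formyl on C4 of rings C, E, F and G; ring G 6-allyloxy) | COc1cc(OC)c(Oc2cc(OC)c(Oc3cc(OC)c(C=O)c(OC)c3Oc3cc(OC)c(Oc4c(Oc5cc(OC)c(C=O)c(Oc6cc(OC)c(C=O)c(OC)c6OCC=C)c5)cc(C=O)c(OC)c4OC)c(OC)c3)c(OC)c2)c(OC)c1 | intermediate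
33 | A-to-G heptamer phenol (ring G 6-hydroxy) | COc1cc(OC)c(Oc2cc(OC)c(Oc3cc(OC)c(C=O)c(OC)c3Oc3cc(OC)c(Oc4c(Oc5cc(OC)c(C=O)c(Oc6cc(OC)c(C=O)c(OC)c6O)c5)cc(C=O)c(OC)c4OC)c(OC)c3)c(OC)c2)c(OC)c1 | intermediate
34 | octamer pentaaldehyde (formyl on C4 of rings C, E, F, G and H; sixteen methoxy groups) | COc1cc(OC)c(Oc2cc(OC)c(Oc3cc(OC)c(C=O)c(OC)c3Oc3cc(OC)c(Oc4c(Oc5cc(OC)c(C=O)c(Oc6cc(OC)c(C=O)c(OC)c6Oc6cc(OC)c(C=O)c(OC)c6)c5)cc(C=O)c(OC)c4OC)c(OC)c3)c(OC)c2)c(OC)c1 | intermediate
35 | octamer pentaformate (formyloxy on C4 of rings C, E, F, G and H) | COc1cc(OC)c(Oc2cc(OC)c(Oc3cc(OC)c(OC=O)c(OC)c3Oc3cc(OC)c(Oc4c(Oc5cc(OC)c(OC=O)c(Oc6cc(OC)c(OC=O)c(OC)c6Oc6cc(OC)c(OC=O)c(OC)c6)c5)cc(OC=O)c(OC)c4OC)c(OC)c3)c(OC)c2)c(OC)c1 | intermediate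
36 | octamer pentaphenol (hydroxyl on C4 of rings C, E, F, G and H; sixteen methoxy groups) | COc1cc(OC)c(Oc2cc(OC)c(Oc3cc(OC)c(O)c(OC)c3Oc3cc(OC)c(Oc4c(Oc5cc(OC)c(O)c(Oc6cc(OC)c(O)c(OC)c6Oc6cc(OC)c(O)c(OC)c6)c5)cc(O)c(OC)c4OC)c(OC)c3)c(OC)c2)c(OC)c1 | intermediate
37 | CNP0309601.0 | Oc1cc(O)c(Oc2cc(O)c(Oc3cc(O)c(O)c(O)c3Oc3cc(O)c(Oc4c(Oc5cc(O)c(O)c(Oc6cc(O)c(O)c(O)c6Oc6cc(O)c(O)c(O)c6)c5)cc(O)c(O)c4O)c(O)c3)c(O)c2)c(O)c1 | target

Total step count: 27.
Longest linear sequence: 18 steps (steps 1 to 4, then steps 14 to 27).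

Steps most likely to fail

Step 26. What may go wrong is electrophilic oxidation of the most electron-rich rings (A, B and D) by the excess peracid, or stalled conversion that leaves mixtures of aldehydes, formates and phenols. The fallback sets out from 34 and comes back to the route at 37. BBr3 in CH2Cl2 first cleaves the sixteen methyl ethers of 34 and should give the hexadecahydroxy pentaaldehyde F1, in which every formyl group has an ortho hydroxyl. Classical Dakin oxidation (H2O2, NaHCO3, degassed H2O/THF, 0 °C, then dilute HCl) then replaces the five formyl groups by hydroxyl through nucleophilic hydroperoxide instead of an electrophilic peracid and should give 37 directly.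

Step 19. What may go wrong is slow addition of the doubly ortho-substituted phenoxide of 27 to a fluoride flanked by two alkoxy groups, so that at the temperature needed aryloxide exchange at the aldehyde-bearing rings scrambles the chain. The fallback sets out from 27 and 13 and comes back to the route at 29. The phenoxide of 27 is coupled (Cs2CO3, DMSO) with bromide 13, whose ortho bromine accelerates the addition inductively, to give the bromo pentamer F2. Miyaura borylation (B2pin2, Pd(dppf)Cl2, KOAc, dioxane) should give the pentamer boronate F3, and NaBO3·4H2O oxidation then gives phenol 29, so that step 20 is not needed.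

Step 27. What may go wrong is incomplete cleavage of some of the sixteen methyl ethers and oxidative loss of the free polyphenol during isolation. The fallback sets out from 36 and comes back to the route at 37. After the BBr3 treatment and methanol quench, the crude polyphenol is acetylated under argon (Ac2O, pyridine) to the henicosaacetate F4, which is stable, can be purified on silica and can be separated from partly methylated material. Degassed HCl in MeOH then removes the acetates as methyl acetate and releases 37.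

Further compounds
F1 | step 26 | octamer pentaaldehyde with sixteen free hydroxyls (formyl on C4 of rings C, E, F, G and H) | Oc1cc(O)c(Oc2cc(O)c(Oc3cc(O)c(C=O)c(O)c3Oc3cc(O)c(Oc4c(Oc5cc(O)c(C=O)c(Oc6cc(O)c(C=O)c(O)c6Oc6cc(O)c(C=O)c(O)c6)c5)cc(C=O)c(O)c4O)c(O)c3)c(O)c2)c(O)c1
F2 | step 19 | A-to-E bromo pentamer (ring E 2-bromo, 4-formyl, 5,6-dimethoxy) | COc1cc(OC)c(Oc2cc(OC)c(Oc3cc(OC)c(C=O)c(OC)c3Oc3cc(OC)c(Oc4c(Br)cc(C=O)c(OC)c4OC)c(OC)c3)c(OC)c2)c(OC)c1
F3 | step 19 | A-to-E pentamer pinacol boronate (ring E 2-boryl) | COc1cc(OC)c(Oc2cc(OC)c(Oc3cc(OC)c(C=O)c(OC)c3Oc3cc(OC)c(Oc4c(B5OC(C)(C)C(C)(C)O5)cc(C=O)c(OC)c4OC)c(OC)c3)c(OC)c2)c(OC)c1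
F4 | step 27 | henicosaacetate of 37 | CC(=O)Oc1cc(OC(C)=O)c(Oc2cc(OC(C)=O)c(Oc3cc(OC(C)=O)c(OC(C)=O)c(OC(C)=O)c3Oc3cc(OC(C)=O)c(Oc4c(Oc5cc(OC(C)=O)c(OC(C)=O)c(Oc6cc(OC(C)=O)c(OC(C)=O)c(OC(C)=O)c6Oc6cc(OC(C)=O)c(OC(C)=O)c(OC(C)=O)c6)c5)cc(OC(C)=O)c(OC(C)=O)c4OC(C)=O)c(OC(C)=O)c3)c(OC(C)=O)c2)c(OC(C)=O)c1
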